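If I want the flask that ends richest in open intermediate, I compare two times: how long substrate takes to turn over, and how long the run lasts.

| flask | substrate | coupling partner | free catalyst | temperature | remark | time |
|---|---|---|---|---|---|---|
| gamma | 0.075 M | 0.18 M | 0.12 mM | 34 °C | run made earlier |  |
| beta | 0.11 M | 0.18 M | 0.12 mM | 75 °C | run made earlier |  |
| Wednesday's | 0.15 M | 0.180 M | 0.12 mM | 65 °C |  | 30 min |
| Tuesday's | 0.15 M | 0.180 M | 0.12 mM | 15 °C |  | 30 min |
| Sunday's | 0.15 M | 0.180 M | 0.12 mM | 90 °C |  | 30 min |
| Thursday's | 0.15 M | 0.180 M | 0.12 mM | 40 °C |  | 30 min |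

- gamma (time / min: open intermediate / %, target / %, substrate / %): 12.0: 9, 0, 85; 40.0: 30, 0, 66; 60.0: 39, 2, 55; 90.0: 56, 0, 44; 150: 71, 2, 30; 180: 74, 1, 21
- beta (time / min: open intermediate / %, target / %, substrate / %): 4.00: 38, 1, 62; 8.00: 50, 6, 44; 12.0: 56, 5, 35; 15.0: 66, 2, 34; 20.0: 65, 7, 29; 25.0: 61, 7, 28

(readings scatter by 2 percentage points)

- the earlier runs were read with a standard deviation of 2 percentage points

* the flask that comes out highest in amount of open intermediate, in percent of the substrate charged, or "all alike" when all lie within 1.5 percentage points (Wednesday's / Tuesday's / Sunday's / Thursday's / all alike)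
* open intermediate at the end, in percent of the substrate charged, Wednesday's
* open intermediate at the end, in percent of the substrate charged, Tuesday's
* open intermediate at the end, in percent of the substrate charged, Sunday's
* open intermediate at the end, in percent of the substrate charged, Thursday's

1. For the early part of a run I treat substrate loss as pseudo-first-order: each minute takes a fixed share of what is left. This is an estimate for little-converted flasks, because the beta run slows later, reading 29 % substrate at 20.0 min and 28 % at 25.0 min.

2. The gamma run keeps 44 % of its substrate at 90.0 min, a rate constant of 0.00912 min⁻¹. The beta run keeps 62 % at 4.00 min, which gives 0.120 min⁻¹. Together these readings give an activation energy of 55.8 kJ mol⁻¹.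

3. At Tuesday's temperature, the filling time, meaning the inverse of that rate constant, is 463 min. The ratio of run time to filling time is 0.0648 for Tuesday's, 0.416 for Thursday's, 2.03 for Wednesday's and 7.95 for Sunday's.

4. The beta run's open intermediate reads its peak, 66 %, at 15.0 min, a ratio of 1.79. Thursday's falls short of that, Sunday's overshoots it, and Wednesday's sits next to it, so I pick Wednesday's. My exponential gives 6.28 % for Tuesday's and 34.0 % for Thursday's.

5. The forecast says Wednesday's, with 63 % for Wednesday's, 7 % for Tuesday's, 45 % for Sunday's and 34 % for Thursday's. Its ground: “Either way, hotter flasks stop earlier.”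

6. The flasks give 67.2 % for Wednesday's, 6.58 % for Tuesday's, 46.3 % for Sunday's and 34.1 % for Thursday's. The forecast stands.

    coupling partner + catalyst intermediate → free catalyst + target (k = 310 M⁻¹ min⁻¹, Ea = 61.0 kJ mol⁻¹)
    target → over-reaction product (k = 0.0240 min⁻¹, Ea = 105 kJ mol⁻¹)
    coupling partner → decomposition product (k = 4.50 × 10⁻⁵ min⁻¹, Ea = 124 kJ mol⁻¹)
    free catalyst + open intermediate ⇌ catalyst intermediate (K = 7.30 M⁻¹, k = 310 M⁻¹ min⁻¹, Ea = 71.0 kJ mol⁻¹, ΔH = 1.00 kJ mol⁻¹)
    substrate + free catalyst ⇌ free catalyst + open intermediate (K = 1.60, k = 2600 M⁻¹ min⁻¹, Ea = 57.0 kJ mol⁻¹, ΔH = −32.0 kJ mol⁻¹)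
    (constants at 90 °C)

Tuesday's flask is unfinished rather than poor. The length of the run is the largest single effect shown there: Tuesday's holds 6.58 % at 30 min and 46.5 % at 300 min, and its filling time of 463 min gives 47.7 % for that longer time.

A flask like Tuesday's kept at 0 °C stretches the filling time to 1660 min, so I reckon 1.79 % in 30 min. It gives 1.84 %.

All runs were generated by integration with constants of no real substance, and the scatter is random.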